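Follow each substrate by the fraction of its own charge still present: f for the left-handed form, g for the right-handed. Each form is half of the pair, so a reading divided by 0.5 is such a fraction.

all flasks: gas 9.9 mM (held)
- Wednesday's: left-handed substrate 0.10 M; right-handed substrate 0.10 M; free catalyst 0.2 mol%; run made earlier
- Monday's: left-handed substrate 0.15 M; right-handed substrate 0.15 M; free catalyst 0.2 mol%; run made earlier
- Saturday's: left-handed substrate 0.20 M; right-handed substrate 0.20 M; free catalyst 0.4 mol%; run made earlier
- flask: left-handed substrate 0.20 M; right-handed substrate 0.20 M; free catalyst 0.2 mol%; time 8.0 d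

| run | time / d | right-handed substrate / % | left-handed substrate / % |
|---|---|---|---|
| Wednesday's | 0.625 | 45 | 36 |
| Wednesday's | 1.04 | 44 | 28 |
| Wednesday's | 1.67 | 38 | 22 |
| Wednesday's | 2.50 | 34 | 15 |
| Wednesday's | 3.00 | 28 | 9 |
| Wednesday's | 5.00 | 19 | 5 |
| Wednesday's | 8.00 | 12 | 4 |
| Monday's | 1.25 | 37 | 19 |
| Monday's | 2.50 | 30 | 8 |
| Monday's | 3.00 | 28 | 5 |
| Monday's | 5.00 | 12 | 0 |
| Monday's | 6.00 | 10 | 2 |
| Monday's | 8.00 | 6 | 0 |
| Saturday's | 1.67 | 17 | 3 |
| Saturday's | 3.00 | 6 | 2 |
| Saturday's | 5.00 | 4 | 0 |
| Saturday's | 6.00 | 2 | 0 |
| Saturday's | 8.00 | 0 | 1 |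

(each reading ± 1.5 percentage points)

- whether the excess of right-handed substrate over left-handed substrate among what is left of the two reaches 95 % by 8.0 d (yes / no)
- the highest excess of right-handed substrate over left-handed substrate among what is left of the two up to 8.0 d

- free catalyst is single-handed; left-handed substrate and right-handed substrate are mirror images of each other, charged as a racemate, each of them at the stated concentration
- at the start none of the gas is in solution

Assume two pseudo-first-order decays on one clock, each with a rate constant proportional to the catalyst concentration. Time and catalyst then cancel from a ratio, the selectivity factor s: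

s = ln f / ln g

Wednesday's readings at 2.50 d give 3.12 for this ratio of logarithms. Saturday's at 1.67 d give 2.61, from a left-handed reading of 3 % that the scatter shakes badly.

Once f is far below g, the excess stands a small correction below 1, so only that correction needs reckoning:

f/g = g^(s − 1), excess ≈ 1 − 2 f/g

Since s is above 1, in this reckoning f/g shrinks as g falls, and the top stands at the last time.

The flask holds twice Wednesday's catalyst concentration, so on the assumption above its clock runs at twice Wednesday's pace, and its g at 8.0 d is the square of the g read from Wednesday's run at 8.00 d: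

g = 5.76 %

f/g = 0.234 %

excess ≈ 99.5 %

With Saturday's s the reckoning still gives 98.0 % for the flask, above the 95 % wanted, so this reckoning says yes.

The forecast also says yes, but with a lower top of 98 %, between 90 % and 99.5 %: “I shade the estimate down and widen the range.”

The flask answers yes, and its top is 99.8 %.

    left-handed product ⇌ right-handed product (k = 0.0710 h⁻¹)
    reagent + catalyst intermediate B → free catalyst + right-handed product (k = 2300 M⁻¹ h⁻¹)
    gas ⇌ reagent, rate k3*(csat - [reagent]) (kL = 18.0 h⁻¹)
    reagent + catalyst intermediate A → free catalyst + left-handed product (k = 5700 M⁻¹ h⁻¹)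
    free catalyst + right-handed substrate ⇌ catalyst intermediate B (K = 2.00 M⁻¹, k = 5100 M⁻¹ h⁻¹)
    2 reagent → self-condensation product (k = 2.00 M⁻¹ h⁻¹)
    free catalyst + left-handed substrate ⇌ catalyst intermediate A (K = 3.20 M⁻¹, k = 970 M⁻¹ h⁻¹)

That top is the excess at 8.00 d, when the right-handed substrate in the flask keeps 5.6 % of its own charge. Put through the s read from Wednesday's run, this fraction gives a reckoned f/g of 0.220 %, a reckoned excess of 99.6 %.

The earlier runs and the new flask were generated by integration for substances that don't exist, and the scatter is random.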